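**Retrosynthetic overview**
1. Target 25 ← acetylation of the tertiary C1–OH and fluoride removal of two aryl silyl ethers from the protected 1‑hydroxypinoresinol 23.
2. Ring A ether ← two-stage reduction (lactol, then silane) of the cis-fused bicyclic lactone 21, whose lactone ring is ring A.
3. Ring B ← closure of the C2 hydroxyl onto a C4 tosylate in triol lactone 19; C1–OH ← hydroxylation of the dianion of β‑hydroxy lactone 16.
4. C1–C2 bond ← intermolecular aldol of the lithium enolate of lactone 12 with protected vanillin 2; the C2 carbinol is then fixed by oxidation and catalytic asymmetric reduction.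
5. Lactone 12 (C5, C6) ← Evans syn‑aldol of succinate imide 6 with 2, then lactonization. Ring order: ring A as γ‑lactone, then ring B, then ring A carbonyl to CH2.

Assumption: Ar = 3‑methoxy‑4‑(triisopropylsilyloxy)phenyl; locants C1–C8 in the explanations are those of the 3,7‑dioxabicyclo[3.3.0]octane core of the target (C1 O‑bearing bridgehead, C2 and C6 aryl carbons, C5 the CH bridgehead, C4 and C8 the CH2 groups); a metal alkoxide that is only protonated on work‑up is not numbered apart from its alcohol.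

**Route**

Step 1
Reactants: 1 vanillin (4‑hydroxy‑3‑methoxybenzaldehyde)
Product: 2 3‑methoxy‑4‑(triisopropylsilyloxy)benzaldehyde (ArCHO)
Conditions: iPr3SiCl, imidazole, DMF, 0 °C → rt
Reagents that add atoms: triisopropylsilyl chloride, CC(C)[Si](Cl)(C(C)C)C(C)C
Why: Silyl etherification masks the phenol as a base‑stable, fluoride‑labile ether that can be removed at the end without touching the tertiary acetate or the benzylic ring ethers.

Step 2
Reactants: 3 (S)‑4‑benzyl‑1,3‑oxazolidin‑2‑one; 4 methyl 4‑chloro‑4‑oxobutanoate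
Product: 6 methyl 4‑[(4S)‑4‑benzyl‑2‑oxo‑1,3‑oxazolidin‑3‑yl]‑4‑oxobutanoate, via lithium salt of the oxazolidinone 5 (not isolated)
Conditions: n‑BuLi, THF, −78 °C; then 4, −78 → 0 °C
Reagents that add atoms: none
Why: N‑Acylation of the lithiated Evans auxiliary by the acid chloride is fast at −78 °C and leaves the methyl ester untouched.

Step 3
Reactants: 6 methyl 4‑[(4S)‑4‑benzyl‑2‑oxo‑1,3‑oxazolidin‑3‑yl]‑4‑oxobutanoate; 2 ArCHO
Product: 8 methyl (3S,4S)‑4‑Ar‑3‑{[(4S)‑4‑benzyl‑2‑oxo‑1,3‑oxazolidin‑3‑yl]carbonyl}‑4‑hydroxybutanoate, via dibutylboron Z‑enolate 7 (not isolated)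
Conditions: Bu2BOTf, iPr2NEt, CH2Cl2, 0 °C; 2, −78 → 0 °C; pH 7 buffer, MeOH, 30% H2O2, 0 °C
Reagents that add atoms: none
Why: Evans boron syn‑aldol addition forms the C5–C6 bond: the Z‑enolate forms only at the imide α‑carbon and adds through a Zimmerman–Traxler chair on the face away from the auxiliary benzyl group, setting C5 and C6 (both S in 8) as the Evans syn pair.

Step 4
Reactants: 8 methyl (3S,4S)‑4‑Ar‑3‑{[(4S)‑4‑benzyl‑2‑oxo‑1,3‑oxazolidin‑3‑yl]carbonyl}‑4‑hydroxybutanoate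
Product: 10 (2S,3S)‑2‑Ar‑5‑oxotetrahydrofuran‑3‑carboxylic acid (trans), via hydroxy acid methyl ester 9 (not isolated)
Conditions: LiOH, 30% H2O2, THF/H2O, 0 °C; Na2SO3; 1 M HCl to pH 2; then pyridinium p‑toluenesulfonate (cat.), CH2Cl2, rt
Reagents that add atoms: hydrogen peroxide (acting as LiOOH, source of the acid OH oxygen), OO
Why: Hydroperoxide cleaves the exocyclic imide carbonyl selectively (auxiliary recovered) and acid‑catalysed lactonization of the γ‑hydroxy ester closes the lactone that becomes ring A, the syn aldol mapping onto the trans lactone with no change at C5 or C6.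

Step 5
Reactants: 10 (2S,3S)‑2‑Ar‑5‑oxotetrahydrofuran‑3‑carboxylic acid
Product: 11 (4R,5S)‑5‑Ar‑4‑(hydroxymethyl)dihydrofuran‑2(3H)‑one
Conditions: BH3·SMe2, THF, 0 °C → rt; MeOH
Reagents that add atoms: none
Why: Chemoselective borane reduction of a carboxylic acid beside a γ‑lactone gives the C4 alcohol under non‑basic conditions that do not allow translactonization.

Step 6
Reactants: 11 (4R,5S)‑5‑Ar‑4‑(hydroxymethyl)dihydrofuran‑2(3H)‑one
Product: 12 (4R,5S)‑5‑Ar‑4‑[(tert‑butyldimethylsilyloxy)methyl]dihydrofuran‑2(3H)‑one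
Conditions: tBuMe2SiCl, imidazole, CH2Cl2, 0 °C → rt
Reagents that add atoms: tert‑butyldimethylsilyl chloride, CC(C)(C)[Si](C)(C)Cl
Why: Silyl protection of the primary alcohol blocks translactonization and makes the lactone safe for enolate chemistry.

Step 7
Reactants: 12 (4R,5S)‑5‑Ar‑4‑[(tert‑butyldimethylsilyloxy)methyl]dihydrofuran‑2(3H)‑one; 2 ArCHO
Product: 14 (3R,4R,5S)‑5‑Ar‑3‑[Ar(hydroxy)methyl]‑4‑[(tert‑butyldimethylsilyloxy)methyl]dihydrofuran‑2(3H)‑one as both carbinol epimers, via lithium enolate 13 (not isolated)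
Conditions: LiN(SiMe3)2, THF, −78 °C; 2, −78 °C; AcOH
Reagents that add atoms: none
Why: Intermolecular aldol addition of the lactone enolate to the second aldehyde unit forms the C1–C2 bond and joins the two aryl halves, the aldehyde entering trans to the neighbouring CH2OSi group, while the carbinol configuration is left open because step 8 erases it.

Step 8
Reactants: 14 the aldol epimer mixture
Product: 15 (3R,4R,5S)‑5‑Ar‑3‑[3‑methoxy‑4‑(triisopropylsilyloxy)benzoyl]‑4‑[(tert‑butyldimethylsilyloxy)methyl]dihydrofuran‑2(3H)‑one (C3 epimerizable, trans form)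
Conditions: Dess–Martin periodinane, CH2Cl2, 0 °C → rt
Reagents that add atoms: none
Why: Dess–Martin oxidation converges both carbinol epimers on one β‑keto lactone without disturbing the silyl ethers.

Step 9
Reactants: 15 the β‑keto lactone
Product: 16 (3R,4R,5S)‑5‑Ar‑3‑[(S)‑Ar(hydroxy)methyl]‑4‑[(tert‑butyldimethylsilyloxy)methyl]dihydrofuran‑2(3H)‑one
Conditions: RuCl[(S,S)‑TsDPEN](p‑cymene) (2 mol %), HCO2H/Et3N (5:2), CH2Cl2, 30 °C
Reagents that add atoms: none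
Why: Noyori asymmetric transfer hydrogenation of the aryl ketone sets C2 under catalyst control (the sense that gives (S)‑1‑arylalkanols with the (S,S) ligand), while the labile C3 centre equilibrates to the trans arrangement.

Step 10
Reactants: 16 the (S)‑carbinol lactone
Product: 18 (3R,4R,5S)‑5‑Ar‑3‑hydroxy‑3‑[(R)‑Ar(hydroxy)methyl]‑4‑[(tert‑butyldimethylsilyloxy)methyl]dihydrofuran‑2(3H)‑one, via dilithium alkoxide enolate 17 (not isolated)
Conditions: LiN(iPr)2 (2.3 equiv), THF, −78 → −40 °C; 2‑(phenylsulfonyl)‑3‑phenyloxaziridine, −78 °C; AcOH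
Reagents that add atoms: 2‑(phenylsulfonyl)‑3‑phenyloxaziridine (Davis oxaziridine), O=S(=O)(c1ccccc1)N1OC1c1ccccc1
Why: Davis α‑hydroxylation of a Fráter–Seebach‑type dianion, which cannot undergo retro‑aldol or β‑elimination, occurs on the face opposite both the CH2OSi group on C5 and the aryl group of the chelated carbinol, so the C1–OH ends trans to C4 and the C2 carbon cis to C4 as ring B requires (the C2 descriptor changes from S to R by priority only).

Step 11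
Reactants: 18 the C1‑hydroxylated lactone
Product: 19 (3R,4R,5S)‑5‑Ar‑3‑hydroxy‑3‑[(R)‑Ar(hydroxy)methyl]‑4‑(hydroxymethyl)dihydrofuran‑2(3H)‑one
Conditions: HF·pyridine, pyridine, THF, 0 °C → rt
Reagents that add atoms: none
Why: Buffered HF·pyridine cleaves the primary alkyl silyl ether much faster than the hindered aryl triisopropylsilyl ethers, and the non‑basic medium avoids translactonization and retro‑aldol of the triol.

Step 12
Reactants: 19 the triol lactone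
Product: 21 (1R,2R,5R,6S)‑2,6‑di‑Ar‑1‑hydroxy‑3,7‑dioxabicyclo[3.3.0]octan‑8‑one, via primary tosylate 20 (not isolated)
Conditions: TsCl, pyridine, 0 °C; then 50 °C
Reagents that add atoms: none
Why: Selective sulfonylation of the only primary hydroxyl followed by intramolecular Williamson‑type 5‑exo‑tet displacement by the C2 hydroxyl closes ring B with C2 untouched, which makes the bicycle cis‑fused and places the C2 aryl group exo.

Step 13
Reactants: 21 the bicyclic hydroxy lactone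
Product: 22 (1R,2R,5R,6S)‑2,6‑di‑Ar‑3,7‑dioxabicyclo[3.3.0]octane‑1,8‑diol (lactol, both C8 anomers)
Conditions: iBu2AlH (3.5 equiv), CH2Cl2, −78 °C; aq KNaC4H4O6
Reagents that add atoms: none
Why: Partial hydride reduction of the lactone at −78 °C stops at the lactol because the tetrahedral aluminium hemiacetal only collapses on work‑up.

Step 14
Reactants: 22 the lactol
Product: 23 (1S,2R,5R,6S)‑2,6‑di‑Ar‑3,7‑dioxabicyclo[3.3.0]octan‑1‑ol
Conditions: Et3SiH, BF3·OEt2, CH2Cl2, −78 → −30 °C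
Reagents that add atoms: none
Why: Ionic reduction of the lactol: BF3 generates the cyclic oxocarbenium ion at C8 and triethylsilane reduces it to the CH2 of ring A, leaving C1, C2, C5 and C6 unchanged (C1 becomes S by priority only).

Step 15
Reactants: 23 the tertiary alcohol
Product: 24 (1S,2R,5R,6S)‑2,6‑di‑Ar‑3,7‑dioxabicyclo[3.3.0]octan‑1‑yl acetate
Conditions: Ac2O, DMAP, Et3N, CH2Cl2, rt → 40 °C
Reagents that add atoms: acetic anhydride, CC(=O)OC(C)=O
Why: DMAP‑catalysed acylation is forcing enough to esterify the hindered bridgehead tertiary alcohol, the only free hydroxyl in 23.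

Step 16
Reactants: 24 the bis‑silyl acetate
Product: 25 1‑acetoxypinoresinol, (1S,2R,5R,6S)‑2,6‑bis(4‑hydroxy‑3‑methoxyphenyl)‑3,7‑dioxabicyclo[3.3.0]octan‑1‑yl acetate
Conditions: Bu4NF, AcOH (1:1), THF, 0 °C
Reagents that add atoms: none
Why: Fluoride‑mediated desilylation buffered with acetic acid frees both phenols without acetate loss and without the hydrogenolysis or acid conditions that would endanger the benzylic ring ethers.

**Compound list**
1 | vanillin | COc1cc(C=O)ccc1O | starting material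
2 | 3‑methoxy‑4‑(triisopropylsilyloxy)benzaldehyde | COc1cc(C=O)ccc1O[Si](C(C)C)(C(C)C)C(C)C | intermediate
3 | (S)‑4‑benzyl‑1,3‑oxazolidin‑2‑one | O=C1N[C@@H](Cc2ccccc2)CO1 | starting material
4 | methyl 4‑chloro‑4‑oxobutanoate | COC(=O)CCC(Cl)=O | starting material
5 | lithium salt of 3 | [Li]N1C(=O)OC[C@@H]1Cc1ccccc1 | intermediate (not isolated)
6 | methyl 4‑[(4S)‑4‑benzyl‑2‑oxo‑1,3‑oxazolidin‑3‑yl]‑4‑oxobutanoate | COC(=O)CCC(=O)N1C(=O)OC[C@@H]1Cc1ccccc1 | intermediate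
7 | dibutylboron Z‑enolate of 6 | CCCCB(CCCC)O/C(=C\CC(=O)OC)N1C(=O)OC[C@@H]1Cc1ccccc1 | intermediate (not isolated)
8 | methyl (3S,4S)‑4‑Ar‑3‑{[(4S)‑4‑benzyl‑2‑oxo‑1,3‑oxazolidin‑3‑yl]carbonyl}‑4‑hydroxybutanoate | COC(=O)C[C@@H]([C@H](O)c1ccc(O[Si](C(C)C)(C(C)C)C(C)C)c(OC)c1)C(=O)N1C(=O)OC[C@@H]1Cc1ccccc1 | intermediate
9 | (2S)‑2‑[(S)‑Ar(hydroxy)methyl]‑4‑methoxy‑4‑oxobutanoic acid | COC(=O)C[C@@H]([C@H](O)c1ccc(O[Si](C(C)C)(C(C)C)C(C)C)c(OC)c1)C(=O)O | intermediate (not isolated)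
10 | (2S,3S)‑2‑Ar‑5‑oxotetrahydrofuran‑3‑carboxylic acid | COc1cc([C@H]2OC(=O)C[C@@H]2C(=O)O)ccc1O[Si](C(C)C)(C(C)C)C(C)C | intermediate
11 | (4R,5S)‑5‑Ar‑4‑(hydroxymethyl)dihydrofuran‑2(3H)‑one | COc1cc([C@H]2OC(=O)C[C@@H]2CO)ccc1O[Si](C(C)C)(C(C)C)C(C)C | intermediate
12 | (4R,5S)‑5‑Ar‑4‑[(tert‑butyldimethylsilyloxy)methyl]dihydrofuran‑2(3H)‑one | COc1cc([C@H]2OC(=O)C[C@@H]2CO[Si](C)(C)C(C)(C)C)ccc1O[Si](C(C)C)(C(C)C)C(C)C | intermediate
13 | lithium enolate of 12 | [Li]OC1=C[C@H](CO[Si](C)(C)C(C)(C)C)[C@@H](c2ccc(O[Si](C(C)C)(C(C)C)C(C)C)c(OC)c2)O1 | intermediate (not isolated)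
14 | (3R,4R,5S)‑5‑Ar‑3‑[Ar(hydroxy)methyl]‑4‑[(tert‑butyldimethylsilyloxy)methyl]dihydrofuran‑2(3H)‑one, both carbinol epimers | COc1cc([C@H]2OC(=O)[C@@H](C(O)c3ccc(O[Si](C(C)C)(C(C)C)C(C)C)c(OC)c3)[C@@H]2CO[Si](C)(C)C(C)(C)C)ccc1O[Si](C(C)C)(C(C)C)C(C)C | intermediate
15 | (3R,4R,5S)‑5‑Ar‑3‑aroyl‑4‑[(tert‑butyldimethylsilyloxy)methyl]dihydrofuran‑2(3H)‑one | COc1cc([C@H]2OC(=O)[C@@H](C(=O)c3ccc(O[Si](C(C)C)(C(C)C)C(C)C)c(OC)c3)[C@@H]2CO[Si](C)(C)C(C)(C)C)ccc1O[Si](C(C)C)(C(C)C)C(C)C | intermediate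
16 | (3R,4R,5S)‑5‑Ar‑3‑[(S)‑Ar(hydroxy)methyl]‑4‑[(tert‑butyldimethylsilyloxy)methyl]dihydrofuran‑2(3H)‑one | COc1cc([C@H]2OC(=O)[C@@H]([C@H](O)c3ccc(O[Si](C(C)C)(C(C)C)C(C)C)c(OC)c3)[C@@H]2CO[Si](C)(C)C(C)(C)C)ccc1O[Si](C(C)C)(C(C)C)C(C)C | intermediate
17 | dilithium alkoxide enolate of 16 | [Li]OC1=C([C@H](O[Li])c2ccc(O[Si](C(C)C)(C(C)C)C(C)C)c(OC)c2)[C@H](CO[Si](C)(C)C(C)(C)C)[C@@H](c2ccc(O[Si](C(C)C)(C(C)C)C(C)C)c(OC)c2)O1 | intermediate (not isolated)
18 | (3R,4R,5S)‑5‑Ar‑3‑hydroxy‑3‑[(R)‑Ar(hydroxy)methyl]‑4‑[(tert‑butyldimethylsilyloxy)methyl]dihydrofuran‑2(3H)‑one | COc1cc([C@H]2OC(=O)[C@](O)([C@H](O)c3ccc(O[Si](C(C)C)(C(C)C)C(C)C)c(OC)c3)[C@@H]2CO[Si](C)(C)C(C)(C)C)ccc1O[Si](C(C)C)(C(C)C)C(C)C | intermediate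
19 | (3R,4R,5S)‑5‑Ar‑3‑hydroxy‑3‑[(R)‑Ar(hydroxy)methyl]‑4‑(hydroxymethyl)dihydrofuran‑2(3H)‑one | COc1cc([C@H]2OC(=O)[C@](O)([C@H](O)c3ccc(O[Si](C(C)C)(C(C)C)C(C)C)c(OC)c3)[C@@H]2CO)ccc1O[Si](C(C)C)(C(C)C)C(C)C | intermediate
20 | primary p‑toluenesulfonate of 19 | COc1cc([C@H]2OC(=O)[C@](O)([C@H](O)c3ccc(O[Si](C(C)C)(C(C)C)C(C)C)c(OC)c3)[C@@H]2COS(=O)(=O)c3ccc(C)cc3)ccc1O[Si](C(C)C)(C(C)C)C(C)C | intermediate (not isolated)
21 | (1R,2R,5R,6S)‑2,6‑di‑Ar‑1‑hydroxy‑3,7‑dioxabicyclo[3.3.0]octan‑8‑one | COc1cc([C@H]2OC(=O)[C@]3(O)[C@@H](c4ccc(O[Si](C(C)C)(C(C)C)C(C)C)c(OC)c4)OC[C@H]23)ccc1O[Si](C(C)C)(C(C)C)C(C)C | intermediate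
22 | (1R,2R,5R,6S)‑2,6‑di‑Ar‑3,7‑dioxabicyclo[3.3.0]octane‑1,8‑diol, both C8 anomers | COc1cc([C@H]2OC(O)[C@]3(O)[C@@H](c4ccc(O[Si](C(C)C)(C(C)C)C(C)C)c(OC)c4)OC[C@H]23)ccc1O[Si](C(C)C)(C(C)C)C(C)C | intermediate
23 | (1S,2R,5R,6S)‑2,6‑di‑Ar‑3,7‑dioxabicyclo[3.3.0]octan‑1‑ol | COc1cc([C@H]2OC[C@]3(O)[C@@H](c4ccc(O[Si](C(C)C)(C(C)C)C(C)C)c(OC)c4)OC[C@H]23)ccc1O[Si](C(C)C)(C(C)C)C(C)C | intermediate
24 | (1S,2R,5R,6S)‑2,6‑di‑Ar‑3,7‑dioxabicyclo[3.3.0]octan‑1‑yl acetate | COc1cc([C@H]2OC[C@]3(OC(C)=O)[C@@H](c4ccc(O[Si](C(C)C)(C(C)C)C(C)C)c(OC)c4)OC[C@H]23)ccc1O[Si](C(C)C)(C(C)C)C(C)C | intermediate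
25 | 1‑acetoxypinoresinol | COc1cc([C@H]2OC[C@]3(OC(C)=O)[C@@H](c4ccc(O)c(OC)c4)OC[C@H]23)ccc1O | target

**Totals and weak points**

Total steps: 16. Longest linear sequence: 15 steps (steps 1 and 3–16 from vanillin; steps 2–16 from the oxazolidinone).

Steps most likely to fail:

- Step 9 (transfer hydrogenation). The catalyst may be slow or poorly selective on this crowded, chiral β‑keto lactone. The fallback sets out from lithium enolate 13 (made from 12 as in step 7) and comes back at 16. Treat 13 with (c‑C6H11)2BCl at −78 °C to give the dicyclohexylboron enolate F1, then add aldehyde 2 and work up with H2O2 at pH 7. The tight chair transition state of the fixed E‑lactone enolate gives the anti aldol on the face trans to the CH2OSi group, which is 16 itself. Steps 8 and 9 are then skipped and the minor syn epimer is removed by chromatography.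

- Step 10 (dianion hydroxylation). Incomplete second deprotonation or addition of the enolate to the sulfonimine by‑product could lower the yield. The fallback sets out from 16 and comes back at 19. Silylate the carbinol (Et3SiOTf, 2,6‑lutidine) to the triethylsilyl ether F2. Form its mono‑enolate with KN(SiMe3)2 at −78 °C and oxidise it with the same oxaziridine, or trap it as the silyl ketene acetal and use dimethyldioxirane (Rubottom oxidation), to reach the tertiary alcohol F3. Here the face is set by the ring substituent alone. The HF·pyridine conditions of step 11 then remove both alkyl silyl groups to give 19.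

- Step 14 (BF3/silane reduction). The Lewis acid may open or epimerize the electron‑rich benzylic ethers. The fallback sets out from 21 and comes back at 23. Reduce the lactone fully with LiBH4 in THF to the triol F4. Close ring A by Mitsunobu cyclodehydration (PPh3, DIAD, THF, 0 °C), in which the primary C8 hydroxyl is activated and displaced by the C6 hydroxyl with retention at C6.

**Further compounds**
F1 | step 9 | dicyclohexylboron enolate of lactone 12 | C1CCCCC1B(C1CCCCC1)OC1=C[C@H](CO[Si](C)(C)C(C)(C)C)[C@@H](c2ccc(O[Si](C(C)C)(C(C)C)C(C)C)c(OC)c2)O1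
F2 | step 10 | (3R,4R,5S)‑5‑Ar‑3‑[(S)‑Ar(triethylsilyloxy)methyl]‑4‑[(tert‑butyldimethylsilyloxy)methyl]dihydrofuran‑2(3H)‑one | COc1cc([C@H]2OC(=O)[C@@H]([C@H](O[Si](CC)(CC)CC)c3ccc(O[Si](C(C)C)(C(C)C)C(C)C)c(OC)c3)[C@@H]2CO[Si](C)(C)C(C)(C)C)ccc1O[Si](C(C)C)(C(C)C)C(C)C
F3 | step 10 | (3R,4R,5S)‑5‑Ar‑3‑hydroxy‑3‑[(R)‑Ar(triethylsilyloxy)methyl]‑4‑[(tert‑butyldimethylsilyloxy)methyl]dihydrofuran‑2(3H)‑one | COc1cc([C@H]2OC(=O)[C@](O)([C@H](O[Si](CC)(CC)CC)c3ccc(O[Si](C(C)C)(C(C)C)C(C)C)c(OC)c3)[C@@H]2CO[Si](C)(C)C(C)(C)C)ccc1O[Si](C(C)C)(C(C)C)C(C)C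
F4 | step 14 | (2R,3S,4R)‑2‑Ar‑4‑[(S)‑Ar(hydroxy)methyl]‑3‑(hydroxymethyl)tetrahydrofuran‑3‑ol | COc1cc([C@@H](O)[C@H]2CO[C@H](c3ccc(O[Si](C(C)C)(C(C)C)C(C)C)c(OC)c3)[C@@]2(O)CO)ccc1O[Si](C(C)C)(C(C)C)C(C)C
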